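The route is cut at both bonds flanking the C6=C7 alkene (C1 = lactone carbonyl, C4 = stereocentre, chain C5–C19; hydroxymethyl carbons C20 on C19, C24 on C7, C25 on C3). That alkene holds C24H2OH on C7 on the same side as C5, which maps onto propargyl alcohol: carbinol carbon C24, internal alkyne carbon C7, terminal carbon C6. In one flask a C8–C20 alkyl Grignard reagent adds anti across the alkyne (C7–C8) and the chelated Z-alkenylmagnesium opens methyl (R)-glycidate at CH2 (C5–C6), importing C4. The precursor is a homofarnesyl-type Grignard reagent with a silylated C20 hydroxyl, made from farnesol; the butenolide ring (O, C1–C4) is closed afterwards.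

Key step: step 8

Remark: (2E,6E)-farnesol, propargyl alcohol, methyl (R)-glycidate and (tributylstannyl)methanol are taken as catalogue chemicals. Compounds 18–22 carry a 1-ethoxyethyl acetal and are mixtures of epimers at the acetal carbon, a centre that disappears in step 14.

Step 1
Reactants: 1 (2E,6E)-farnesol
Product: 2 (2E,6E)-farnesal
Conditions: TEMPO (10 mol %), PhI(OAc)2, MeCN/pH 7 phosphate buffer, 0 °C
Reagents that add atoms: none
Why: Nitroxyl-catalysed oxidation of a primary allylic alcohol stops at the enal and, being close to neutral, should leave the 2E geometry untouched.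

Step 2
Reactants: 2 (2E,6E)-farnesal
Product: 3 (3E,7E)-4,8,12-trimethyltrideca-1,3,7,11-tetraene
Conditions: Ph3PCH3Br, n-BuLi, THF, 0 °C; then 2, −78 °C → rt
Reagents that add atoms: methyltriphenylphosphonium bromide, C[P+](c1ccccc1)(c1ccccc1)c1ccccc1.[Br-]
Why: Wittig methylenation of the enal with the non-stabilised ylide should give the terminal diene without disturbing the trisubstituted alkenes.

Step 3
Reactants: 3 (3E,7E)-4,8,12-trimethyltrideca-1,3,7,11-tetraene
Product: 5 (3E,7E)-4,8,12-trimethyltrideca-3,7,11-trien-1-ol (homofarnesol), via B-alkyl-9-BBN 4 (not isolated)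
Conditions: 9-BBN (1.05 equiv), THF, 0 °C → rt; then NaOH aq, H2O2, 0 °C
Reagents that add atoms: hydrogen peroxide, OO
Why: Hydroboration–oxidation with a bulky dialkylborane is selective for the monosubstituted end of the diene and places boron, then oxygen, on the terminal carbon, so the three trisubstituted alkenes should survive.

Step 4
Reactants: 5 (3E,7E)-4,8,12-trimethyltrideca-3,7,11-trien-1-ol
Product: 6 (3E,7E)-1-bromo-4,8,12-trimethyltrideca-3,7,11-triene (homofarnesyl bromide)
Conditions: CBr4, PPh3, CH2Cl2, 0 °C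
Reagents that add atoms: carbon tetrabromide, BrC(Br)(Br)Br
Why: The Appel reaction converts the primary homoallylic alcohol into the bromide under neutral conditions by SN2 displacement of an oxyphosphonium group.

Step 5
Reactants: 6 (3E,7E)-1-bromo-4,8,12-trimethyltrideca-3,7,11-triene
Product: 7 (2E,6E,10E)-13-bromo-2,6,10-trimethyltrideca-2,6,10-trien-1-ol
Conditions: SeO2 (0.2 equiv), t-BuOOH (70 % aq, 3 equiv), salicylic acid (0.1 equiv), CH2Cl2, 0 °C → rt
Reagents that add atoms: tert-butyl hydroperoxide, CC(C)(C)OO; selenium dioxide, O=[Se]=O (catalytic oxygen carrier)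
Why: Allylic oxidation by the ene reaction and [2,3]-sigmatropic shift of SeO2 prefers the E-methyl of the terminal isopropylidene group of a polyprenyl chain and should give the E-allylic alcohol, the alkyl bromide being inert and serving as the masked C8 terminus.

Step 6
Reactants: 7 (2E,6E,10E)-13-bromo-2,6,10-trimethyltrideca-2,6,10-trien-1-ol
Product: 8 {[(2E,6E,10E)-13-bromo-2,6,10-trimethyltrideca-2,6,10-trienyl]oxy}(tert-butyl)dimethylsilane
Conditions: TBSCl, imidazole, CH2Cl2, 0 °C → rt
Reagents that add atoms: tert-butyldimethylsilyl chloride, CC(C)(C)[Si](C)(C)Cl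
Why: Silyl ether formation at the unhindered primary allylic hydroxyl is fast and leaves the primary bromide untouched.

Step 7
Reactants: 8 {[(2E,6E,10E)-13-bromo-2,6,10-trimethyltrideca-2,6,10-trienyl]oxy}(tert-butyl)dimethylsilane
Product: 9 (3E,7E,11E)-13-{[tert-butyl(dimethyl)silyl]oxy}-4,8,12-trimethyltrideca-3,7,11-trienylmagnesium bromide, used as a titrated THF solution
Conditions: Mg turnings (I2-activated), THF, 35 °C
Reagents that add atoms: magnesium, [Mg]
Why: Grignard formation by insertion of magnesium into the primary C–Br bond tolerates the allylic silyl ether, and a homoallylic carbon–magnesium bond next to a trisubstituted alkene should not scramble the alkene geometry.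

Step 8
Reactants: 9 (3E,7E,11E)-13-{[tert-butyl(dimethyl)silyl]oxy}-4,8,12-trimethyltrideca-3,7,11-trienylmagnesium bromide; 10 propargyl alcohol; 11 methyl (R)-glycidate
Product: 14 methyl (2R,4Z,8E,12E,16E)-18-{[tert-butyl(dimethyl)silyl]oxy}-2-hydroxy-5-(hydroxymethyl)-9,13,17-trimethyloctadeca-4,8,12,16-tetraenoate, via bromomagnesium prop-2-yn-1-olate 12 (not isolated), via oxamagnesacycle 13 (not isolated)
Conditions: 10, EtMgBr (1.0 equiv to 10), THF, 0 °C; CuI (10 mol %), then 9 (0.9 equiv), THF/Et2O, −10 °C → rt; then 11 (1.2 equiv), −40 → −15 °C; aq NH4Cl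
Reagents that add atoms: none
Why: Proposed new method: the closest known reaction types are the CuI-catalysed anti-carbomagnesiation of propargyl alcohol with electrophilic capture of the resulting chelate, and the CuI-catalysed opening of glycidic esters at C3 by alkenyl Grignard reagents; using the epoxide as the capturing electrophile in the same flask is the untested part. The magnesium alkoxide 12 steers the alkyl group of 9 to the internal alkyne carbon (C7–C8 bond) while magnesium arrives anti at the terminal carbon, where the five-membered chelate 13 holds it cis to CH2O. The CuI already present should pass this alkenyl group to copper, and the alkenylcopper attacks the unsubstituted CH2 of 11 in an SN2 opening with retention at the alkenyl carbon (C5–C6 bond), so that C5 ends cis to C24 and the C6=C7 alkene is Z. No ring is closed in the product, chelate 13 being transient, and no stereocentre is created: C4 arrives with its R configuration from 11 because the reacting carbon is the achiral CH2. The step needs regio- and anti-selectivity in the carbomagnesiation, which alkoxide chelation supplies, and attack at the epoxide CH2 instead of the ester, which a soft alkenylcopper at −40 °C favours. Forming 12 with sacrificial EtMgBr spares the valuable reagent 9, and keeping 9 limiting leaves no alkylmagnesium to add to the ester.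

Step 9
Reactants: 14 methyl (2R,4Z,8E,12E,16E)-18-{[tert-butyl(dimethyl)silyl]oxy}-2-hydroxy-5-(hydroxymethyl)-9,13,17-trimethyloctadeca-4,8,12,16-tetraenoate
Product: 15 methyl (2R,4Z,8E,12E,16E)-18-{[tert-butyl(dimethyl)silyl]oxy}-5-({[tert-butyl(dimethyl)silyl]oxy}methyl)-2-hydroxy-9,13,17-trimethyloctadeca-4,8,12,16-tetraenoate
Conditions: TBSCl (1.05 equiv), imidazole, CH2Cl2, −20 → 0 °C
Reagents that add atoms: tert-butyldimethylsilyl chloride, CC(C)(C)[Si](C)(C)Cl
Why: Chemoselective silylation should take the primary allylic C24 hydroxyl well before the secondary hydroxyl, which is hindered and deactivated by the adjacent ester.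

Step 10
Reactants: 15 methyl (2R,4Z,8E,12E,16E)-18-{[tert-butyl(dimethyl)silyl]oxy}-5-({[tert-butyl(dimethyl)silyl]oxy}methyl)-2-hydroxy-9,13,17-trimethyloctadeca-4,8,12,16-tetraenoate
Product: 16 (2R,4Z,8E,12E,16E)-18-{[tert-butyl(dimethyl)silyl]oxy}-5-({[tert-butyl(dimethyl)silyl]oxy}methyl)-2-hydroxy-N-methoxy-N,9,13,17-tetramethyloctadeca-4,8,12,16-tetraenamide
Conditions: MeNH(OMe)·HCl (2.5 equiv), i-PrMgCl (6 equiv), THF, −20 → 0 °C
Reagents that add atoms: N,O-dimethylhydroxylamine hydrochloride, CNOC.Cl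
Why: Aminolysis of the methyl ester by the chloromagnesium amide gives the N-methoxy-N-methylamide, and the C4 alkoxide formed first prevents enolisation, so the stereocentre should be retained.

Step 11
Reactants: 17 (tributylstannyl)methanol
Product: 18 tributyl[(1-ethoxyethoxy)methyl]stannane
Conditions: ethyl vinyl ether, PPTS (cat.), CH2Cl2, 0 °C → rt
Reagents that add atoms: ethyl vinyl ether, C=COCC
Why: Acid-catalysed addition of the alcohol to the enol ether gives the mixed acetal, a base-stable and acid-labile mask for the hydroxymethyl anion equivalent.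

Step 12
Reactants: 16 (2R,4Z,8E,12E,16E)-18-{[tert-butyl(dimethyl)silyl]oxy}-5-({[tert-butyl(dimethyl)silyl]oxy}methyl)-2-hydroxy-N-methoxy-N,9,13,17-tetramethyloctadeca-4,8,12,16-tetraenamide; 18 tributyl[(1-ethoxyethoxy)methyl]stannane
Product: 20 (3R,5Z,9E,13E,17E)-19-{[tert-butyl(dimethyl)silyl]oxy}-6-({[tert-butyl(dimethyl)silyl]oxy}methyl)-1-(1-ethoxyethoxy)-3-hydroxy-10,14,18-trimethylnonadeca-5,9,13,17-tetraen-2-one, via (1-ethoxyethoxy)methyllithium 19 (not isolated)
Conditions: 18 (2.5 equiv), n-BuLi (2.4 equiv), THF, −78 °C; then 16, −78 → −50 °C; aq NH4Cl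
Reagents that add atoms: none
Why: Tin–lithium exchange gives the α-alkoxymethyllithium, whose first equivalent deprotonates the C4 hydroxyl and whose second adds to the amide to form a chelated tetrahedral adduct that releases the ketone only on work-up (Weinreb ketone synthesis), the C4 alkoxide shielding the stereocentre from enolisation.

Step 13
Reactants: 20 (3R,5Z,9E,13E,17E)-19-{[tert-butyl(dimethyl)silyl]oxy}-6-({[tert-butyl(dimethyl)silyl]oxy}methyl)-1-(1-ethoxyethoxy)-3-hydroxy-10,14,18-trimethylnonadeca-5,9,13,17-tetraen-2-one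
Product: 22 (5R)-5-[(2Z,6E,10E,14E)-16-{[tert-butyl(dimethyl)silyl]oxy}-3-({[tert-butyl(dimethyl)silyl]oxy}methyl)-7,11,15-trimethylhexadeca-2,6,10,14-tetraenyl]-4-[(1-ethoxyethoxy)methyl]furan-2(5H)-one, via phosphoranylidene acetate ester 21 (not isolated)
Conditions: Ph3P=C=C=O (1.3 equiv), toluene, 80 °C
Reagents that add atoms: (triphenylphosphoranylidene)ketene, O=C=C=P(c1ccccc1)(c1ccccc1)c1ccccc1
Why: The C4 hydroxyl adds to the ketene carbon to give an acyl ylide that closes onto the neighbouring ketone by intramolecular Wittig olefination, a five-membered ring closure that can only give the endocyclic alkene, while C4 takes no part in bond formation and should keep its R configuration.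

Step 14
Reactants: 22 (5R)-5-[(2Z,6E,10E,14E)-16-{[tert-butyl(dimethyl)silyl]oxy}-3-({[tert-butyl(dimethyl)silyl]oxy}methyl)-7,11,15-trimethylhexadeca-2,6,10,14-tetraenyl]-4-[(1-ethoxyethoxy)methyl]furan-2(5H)-one
Product: 23 hippolide F, (5R)-4-(hydroxymethyl)-5-[(2Z,6E,10E,14E)-16-hydroxy-3-(hydroxymethyl)-7,11,15-trimethylhexadeca-2,6,10,14-tetraenyl]furan-2(5H)-one
Conditions: CSA (0.2 equiv), MeOH, 0 °C → rt; NaHCO3
Reagents that add atoms: none
Why: Acid-catalysed methanolysis should remove both primary allylic silyl ethers and the acetal in one operation under conditions too mild to ionise the allylic alcohols and free of base, so the butenolide C4–H is not enolised.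

Compound list
1 | (2E,6E)-farnesol | CC(C)=CCC/C(C)=C/CC/C(C)=C/CO | starting material
2 | (2E,6E)-farnesal, (2E,6E)-3,7,11-trimethyldodeca-2,6,10-trienal | CC(C)=CCC/C(C)=C/CC/C(C)=C/C=O | intermediate
3 | (3E,7E)-4,8,12-trimethyltrideca-1,3,7,11-tetraene | CC(C)=CCC/C(C)=C/CC/C(C)=C/C=C | intermediate
4 | 9-[(3E,7E)-4,8,12-trimethyltrideca-3,7,11-trienyl]-9-borabicyclo[3.3.1]nonane | CC(C)=CCC/C(C)=C/CC/C(C)=C/CCB1C2CCCC1CCC2 | intermediate (not isolated)
5 | (3E,7E)-4,8,12-trimethyltrideca-3,7,11-trien-1-ol (homofarnesol) | CC(C)=CCC/C(C)=C/CC/C(C)=C/CCO | intermediate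
6 | (3E,7E)-1-bromo-4,8,12-trimethyltrideca-3,7,11-triene | CC(C)=CCC/C(C)=C/CC/C(C)=C/CCBr | intermediate
7 | (2E,6E,10E)-13-bromo-2,6,10-trimethyltrideca-2,6,10-trien-1-ol | C/C(=C\CC/C(C)=C/CC/C(C)=C/CCBr)CO | intermediate
8 | {[(2E,6E,10E)-13-bromo-2,6,10-trimethyltrideca-2,6,10-trienyl]oxy}(tert-butyl)dimethylsilane | C/C(=C\CC/C(C)=C/CC/C(C)=C/CCBr)CO[Si](C)(C)C(C)(C)C | intermediate
9 | (3E,7E,11E)-13-{[tert-butyl(dimethyl)silyl]oxy}-4,8,12-trimethyltrideca-3,7,11-trienylmagnesium bromide | C/C(=C\CC/C(C)=C/CC/C(C)=C/CC[Mg]Br)CO[Si](C)(C)C(C)(C)C | intermediate (key-step precursor, used in solution)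
10 | propargyl alcohol | C#CCO | starting material
11 | methyl (R)-glycidate | COC(=O)[C@H]1CO1 | starting material
12 | bromomagnesium prop-2-yn-1-olate | C#CCO[Mg]Br | intermediate (not isolated)
13 | 4-[(3E,7E,11E)-13-{[tert-butyl(dimethyl)silyl]oxy}-4,8,12-trimethyltrideca-3,7,11-trienyl]-1-oxa-2-magnesacyclopent-3-ene | [Mg]1OCC(CC/C=C(\C)CC/C=C(\C)CC/C=C(\C)CO[Si](C)(C)C(C)(C)C)=C1 | intermediate (not isolated)
14 | methyl (2R,4Z,8E,12E,16E)-18-{[tert-butyl(dimethyl)silyl]oxy}-2-hydroxy-5-(hydroxymethyl)-9,13,17-trimethyloctadeca-4,8,12,16-tetraenoate | C/C(=C\CC/C(C)=C/CC/C(C)=C/CC/C(=C/C[C@@H](O)C(=O)OC)CO)CO[Si](C)(C)C(C)(C)C | intermediate (key-step product)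
15 | methyl (2R,4Z,8E,12E,16E)-18-{[tert-butyl(dimethyl)silyl]oxy}-5-({[tert-butyl(dimethyl)silyl]oxy}methyl)-2-hydroxy-9,13,17-trimethyloctadeca-4,8,12,16-tetraenoate | C/C(=C\CC/C(C)=C/CC/C(C)=C/CC/C(=C/C[C@@H](O)C(=O)OC)CO[Si](C)(C)C(C)(C)C)CO[Si](C)(C)C(C)(C)C | intermediate
16 | (2R,4Z,8E,12E,16E)-18-{[tert-butyl(dimethyl)silyl]oxy}-5-({[tert-butyl(dimethyl)silyl]oxy}methyl)-2-hydroxy-N-methoxy-N,9,13,17-tetramethyloctadeca-4,8,12,16-tetraenamide | C/C(=C\CC/C(C)=C/CC/C(C)=C/CC/C(=C/C[C@@H](O)C(=O)N(C)OC)CO[Si](C)(C)C(C)(C)C)CO[Si](C)(C)C(C)(C)C | intermediate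
17 | (tributylstannyl)methanol | CCCC[Sn](CCCC)(CCCC)CO | starting material
18 | tributyl[(1-ethoxyethoxy)methyl]stannane (acetal carbon racemic) | CCCC[Sn](CCCC)(CCCC)COC(C)OCC | intermediate
19 | (1-ethoxyethoxy)methyllithium (acetal carbon racemic) | [Li]COC(C)OCC | intermediate (not isolated)
20 | (3R,5Z,9E,13E,17E)-19-{[tert-butyl(dimethyl)silyl]oxy}-6-({[tert-butyl(dimethyl)silyl]oxy}methyl)-1-(1-ethoxyethoxy)-3-hydroxy-10,14,18-trimethylnonadeca-5,9,13,17-tetraen-2-one (both acetal epimers) | C/C(=C\CC/C(C)=C/CC/C(C)=C/CC/C(=C/C[C@@H](O)C(=O)COC(C)OCC)CO[Si](C)(C)C(C)(C)C)CO[Si](C)(C)C(C)(C)C | intermediate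
21 | (triphenylphosphoranylidene)acetate ester of 20 at the C3 hydroxyl (both acetal epimers) | C/C(=C\CC/C(C)=C/CC/C(C)=C/CC/C(=C/C[C@@H](OC(=O)C=P(c1ccccc1)(c1ccccc1)c1ccccc1)C(=O)COC(C)OCC)CO[Si](C)(C)C(C)(C)C)CO[Si](C)(C)C(C)(C)C | intermediate (not isolated)
22 | (5R)-5-[(2Z,6E,10E,14E)-16-{[tert-butyl(dimethyl)silyl]oxy}-3-({[tert-butyl(dimethyl)silyl]oxy}methyl)-7,11,15-trimethylhexadeca-2,6,10,14-tetraenyl]-4-[(1-ethoxyethoxy)methyl]furan-2(5H)-one (both acetal epimers) | C/C(=C\CC/C(C)=C/CC/C(C)=C/CC/C(=C/C[C@H]1OC(=O)C=C1COC(C)OCC)CO[Si](C)(C)C(C)(C)C)CO[Si](C)(C)C(C)(C)C | intermediate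
23 | hippolide F, (5R)-4-(hydroxymethyl)-5-[(2Z,6E,10E,14E)-16-hydroxy-3-(hydroxymethyl)-7,11,15-trimethylhexadeca-2,6,10,14-tetraenyl]furan-2(5H)-one | C/C(=C\CC/C(C)=C/CC/C(C)=C/CC/C(=C/C[C@H]1OC(=O)C=C1CO)CO)CO | target

Total step count: 14.
Longest linear sequence: 13 steps (steps 1–10 and 12–14 from farnesol); step 11 is a one-step side branch that prepares the stannane.

Steps most likely to fail

1. Step 8. The chelated alkenylmagnesium 13 is an alkenylmagnesium alkoxide of low nucleophilicity and may pass its alkenyl group to copper too slowly. Bromide opening of the epoxide by MgBr2, addition to the ester, closure of the C24 alkoxide onto the ester, or simple protonation on work-up could then outrun C5–C6 bond formation. The fallback sets out from 9 and 10 and comes back at 15. The carbomagnesiation is run as in step 8, but the chelate is quenched with I2 at −10 °C, a known capture, to give (2Z)-3-iodo-2-[(3E,7E,11E)-13-{[tert-butyl(dimethyl)silyl]oxy}-4,8,12-trimethyltrideca-3,7,11-trienyl]prop-2-en-1-ol F1. TBSCl and imidazole convert it into the bis-silyl ether of the iodoalkenol F2. Iodine–magnesium exchange with i-PrMgCl·LiCl (THF, 0 °C → rt) gives the unchelated, more reactive (Z)-alkenylmagnesium chloride F3. With CuI (10 mol %) at −40 °C, this reagent opens 11 at CH2 and gives 15 directly, so step 9 is no longer needed.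

2. Step 13. Configuration at C4 may erode by enolisation or acyloin-type transposition of the α-hydroxy ketone while the ylide cascade is heated, and acylation of the hindered hydroxyl by the cumulated ylide may be slow. The fallback sets out from 20 and comes back at 22. The C4 hydroxyl is esterified with diethylphosphonoacetic acid (DCC, cat. DMAP, CH2Cl2, 0 °C) to give the diethylphosphonoacetate of 20 F4. Intramolecular Horner–Wadsworth–Emmons closure with LiCl and i-Pr2NEt in MeCN at 0 °C then forms the butenolide 22 without heating.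

3. Step 5. Site selectivity among three similar trisubstituted alkenes may be poor, and over-oxidation to the enal may occur, because neither internal alkene of 6 is electronically deactivated. The fallback sets out from 1 and comes back at 8, with the oxidation moved to a substrate whose proximal alkene is shielded by an allylic ester.
- Ac2O and pyridine give (2E,6E)-farnesyl acetate F5.
- SeO2 and t-BuOOH give (2E,6E,10E)-12-hydroxyfarnesyl acetate F6.
- TBSCl and imidazole give the silyl ether of that hydroxy acetate F7.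
- K2CO3 in MeOH gives (2E,6E,10E)-12-silyloxyfarnesol F8.
- TEMPO and PhI(OAc)2 give the 12-silyloxyfarnesal F9.
- Ph3P=CH2 gives the silyloxy tetraene F10.
- 9-BBN, then NaOH and H2O2, gives the 13-silyloxy homofarnesol F11.
- Appel bromination (CBr4, PPh3) of F11 gives 8.

Further compounds
F1 | step 8 | (2Z)-3-iodo-2-[(3E,7E,11E)-13-{[tert-butyl(dimethyl)silyl]oxy}-4,8,12-trimethyltrideca-3,7,11-trienyl]prop-2-en-1-ol | OC/C(CC/C=C(\C)CC/C=C(\C)CC/C=C(\C)CO[Si](C)(C)C(C)(C)C)=C\I
F2 | step 8 | tert-butyldimethylsilyl ether of F1 at the allylic hydroxyl | CC(C)(C)[Si](C)(C)OC/C(CC/C=C(\C)CC/C=C(\C)CC/C=C(\C)CO[Si](C)(C)C(C)(C)C)=C\I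
F3 | step 8 | (Z)-alkenylmagnesium chloride from F2 (as its LiCl complex in solution) | CC(C)(C)[Si](C)(C)OC/C(CC/C=C(\C)CC/C=C(\C)CC/C=C(\C)CO[Si](C)(C)C(C)(C)C)=C\[Mg]Cl
F4 | step 13 | diethylphosphonoacetate ester of 20 at the C3 hydroxyl | C/C(=C\CC/C(C)=C/CC/C(C)=C/CC/C(=C/C[C@@H](OC(=O)CP(=O)(OCC)OCC)C(=O)COC(C)OCC)CO[Si](C)(C)C(C)(C)C)CO[Si](C)(C)C(C)(C)C
F5 | step 5 | (2E,6E)-farnesyl acetate | CC(C)=CCC/C(C)=C/CC/C(C)=C/COC(C)=O
F6 | step 5 | (2E,6E,10E)-12-hydroxy-3,7,11-trimethyldodeca-2,6,10-trienyl acetate | C/C(=C\CC/C(C)=C/CC/C(C)=C/COC(C)=O)CO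
F7 | step 5 | (2E,6E,10E)-12-{[tert-butyl(dimethyl)silyl]oxy}-3,7,11-trimethyldodeca-2,6,10-trienyl acetate | C/C(=C\CC/C(C)=C/CC/C(C)=C/COC(C)=O)CO[Si](C)(C)C(C)(C)C
F8 | step 5 | (2E,6E,10E)-12-{[tert-butyl(dimethyl)silyl]oxy}-3,7,11-trimethyldodeca-2,6,10-trien-1-ol | C/C(=C\CC/C(C)=C/CC/C(C)=C/CO)CO[Si](C)(C)C(C)(C)C
F9 | step 5 | (2E,6E,10E)-12-{[tert-butyl(dimethyl)silyl]oxy}-3,7,11-trimethyldodeca-2,6,10-trienal | C/C(=C\CC/C(C)=C/CC/C(C)=C/C=O)CO[Si](C)(C)C(C)(C)C
F10 | step 5 | tert-butyl(dimethyl){[(2E,6E,10E)-2,6,10-trimethyltrideca-2,6,10,12-tetraenyl]oxy}silane | C/C(=C\CC/C(C)=C/CC/C(C)=C/C=C)CO[Si](C)(C)C(C)(C)C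
F11 | step 5 | (3E,7E,11E)-13-{[tert-butyl(dimethyl)silyl]oxy}-4,8,12-trimethyltrideca-3,7,11-trien-1-ol | C/C(=C\CC/C(C)=C/CC/C(C)=C/CCO)CO[Si](C)(C)C(C)(C)C
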